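Cuts: the two O-methyl masks and a CO2tBu helper on C1' come off last. C1'–C2 is cut to 2-thioxochromene 6 and α-bromo ester 10, which the sulfur on C2 holds together for the event. Ring B (the pyranone) is cut at O1–C2 and C2–C3 to CS2 and acetophenone 4, and 4 goes back to acetic acid and 2,6-dimethoxytoluene 1.
Forward order: ring A (the benzene ring) is bought and receives its phenol oxygen, then its acetyl group. Ring B is closed with CS2, whose carbon becomes C2. The C30 acid derivative is joined in step 5, and one unmasking step ends the route.
Enabling feature: C2 is the β-carbon of the vinylogous ester O1–C2=C3–C4=O of ring B, so a C2–S derivative is a vinylogous thioester. It can take up a sulfur-tethered carbanion with C4=O as electron sink; a thiirane serves as temporary ring and PPh3 removes the sulfur. C1' is the α-carbon of a C30 fatty acid, whose carboxyl group serves bromination, S-alkylation and deprotonation and then leaves as CO2, which gives the odd C29 chain.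
The 6-methyl (not 8-methyl) pattern comes from the mirror symmetry of phenol 3: both open ring positions are equivalent, and only one oxygen is free to become O1.
Stereochemistry: the target has no stereocentre. C1' is a racemic stereocentre in 9 to 13 and becomes CH2 in step 6.

Key step: step 5

Assumption: the side chain of the target is read as unbranched C29H59 (n-nonacosyl), which makes triacontanoic acid the matching C30 acid. Compounds 1 and 7 are taken as commercial.

Step 1
Reactants: 1 2,6-dimethoxytoluene
Product: 3 3,5-dimethoxy-4-methylphenol, via aryl boronate 2 (not isolated)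
Conditions: [Ir(OMe)(cod)]2 (cat.), dtbpy (cat.), B2pin2, THF, 80 °C; then 30% H2O2, aq. NaOH, 0 °C
Reagents that add atoms: bis(pinacolato)diboron CC1(C)OB(OC1(C)C)B1OC(C)(C)C(C)(C)O1 (boryl group of 2); hydrogen peroxide OO (phenol oxygen of 3)
Why: Sterically governed iridium-catalysed aromatic C–H borylation should touch only the C–H bond para to the methyl group, the one position of this 1,2,3-trisubstituted ring without an ortho substituent, and oxidation of the boronate puts the oxygen at the same carbon (borylation–oxidation sequence).

Step 2
Reactants: 3 3,5-dimethoxy-4-methylphenol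
Product: 4 1-(6-hydroxy-2,4-dimethoxy-3-methylphenyl)ethanone
Conditions: AcOH, BF3·OEt2, 85 °C; then H2O
Reagents that add atoms: acetic acid CC(=O)O
Why: This is a Friedel–Crafts ortho-acylation of a phloroglucinol-type ring with the BF3–acetic acid system, as practised on 3,4,5-trimethoxyphenol; the two open positions of 3 are equivalent and the para position is blocked, so a single hydroxy ketone should form in which the only free OH is the future O1 and the methyl group lies between the two methoxy groups (future C6).

Step 3
Reactants: 4 1-(6-hydroxy-2,4-dimethoxy-3-methylphenyl)ethanone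
Product: 6 4-hydroxy-5,7-dimethoxy-6-methyl-2H-chromene-2-thione, via dithioacid salt 5 (not isolated)
Conditions: KOtBu (3.3 equiv), CS2, toluene–THF, 10 °C → rt; then aq. HCl
Reagents that add atoms: carbon disulfide S=C=S
Why: Claisen-type thioacylation of the ketone enolate with CS2 is followed on acidification by addition–elimination of the phenol oxygen at the dithioacid carbon with loss of H2S (6-exo-trig), the standard route from 2-hydroxyacetophenones to 4-hydroxy-2H-chromene-2-thiones; only one phenol oxygen is free, so ring B can close in one direction only.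

Step 4
Reactants: 7 triacontanoic acid
Product: 10 tert-butyl 2-bromotriacontanoate (racemic), via triacontanoyl chloride 8 (not isolated), via 2-bromotriacontanoyl chloride 9 (not isolated)
Conditions: SOCl2, 1,2-dichloroethane, 70 °C; NBS, HBr (cat.), 85 °C; evaporation; t-BuOH, pyridine, CH2Cl2, 0 °C → rt
Reagents that add atoms: thionyl chloride O=S(Cl)Cl (chlorine of 8 and 9); N-bromosuccinimide O=C1CCC(=O)N1Br; tert-butanol CC(C)(C)O
Why: This is a Hell–Volhard–Zelinsky-type α-bromination run on the acid chloride, whose enol is brominated by NBS under HBr catalysis, followed by alcoholysis of the α-bromo acid chloride; the new stereocentre is racemic and is erased in step 6.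

Step 5
Reactants: 6 4-hydroxy-5,7-dimethoxy-6-methyl-2H-chromene-2-thione; 10 tert-butyl 2-bromotriacontanoate
Product: 12 tert-butyl 2-(5,7-dimethoxy-6-methyl-4-oxo-4H-chromen-2-yl)triacontanoate (racemic), via thioether 11 (not isolated)
Conditions: NaH, Bu4NI (cat.), THF, 0 → 55 °C; then PPh3, NaN(SiMe3)2, THF–toluene, 0 → 70 °C; AcOH quench
Reagents that add atoms: none
Why: Proposed new method: the soft thiolate of 6 displaces bromide from 10 (SN2 at an α-halo ester) and ties the two halves together through sulfur as 11; NaN(SiMe3)2 then removes the C1'–H, acidified by ester and sulfur, and the enolate carbon adds to C2, the β-carbon of the vinylogous thioester S–C2=C3–C4=O of ring B, with the sodium-bound C4=O as electron sink. This 3-exo-trig closure gives a spiro thiirane, the only ring closed in the step and a temporary one, which PPh3 should desulfurise to Ph3P=S and the dienolate of 12, while the open α-thiolate reached by C2–S cleavage stays in equilibrium with the thiirane and drains through it. The closest known reaction type is the Eschenmoser sulfide contraction, established for thiolactam-derived thioiminium salts and, in its thioester version, for S-(2-oxoalkyl) thioesters that give β-dicarbonyl compounds; here the acceptor is the vinylogue of such a thioester. Site selectivity is fixed by the tether, because from sulfur the carbanion can reach only C2 (C4 lies trans to sulfur across C2=C3, so a five-membered closure is geometrically excluded), and a second chain cannot be transferred because 12 leaves the reaction as its unreactive dienolate. The driving force is the exchange of an ester enolate and a C–S bond for a delocalised dienolate, a C–C bond and the P=S bond. The new stereocentre at C1' forms without control as a racemate, which is harmless because it becomes CH2 in step 6.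

Step 6
Reactants: 12 tert-butyl 2-(5,7-dimethoxy-6-methyl-4-oxo-4H-chromen-2-yl)triacontanoate
Product: 14 5,7-dihydroxy-6-methyl-2-nonacosyl-4H-chromen-4-one, via acid 13 (not isolated)
Conditions: BBr3 (6 equiv), CH2Cl2, 0 °C → rt; ice–water; then 1,4-dioxane, 100 °C
Reagents that add atoms: none
Why: BBr3 ether cleavage should remove both aryl methyl groups (the one at C5 helped by chelation to C4=O) and the tert-butyl ester, and the freed acid 13, a vinylogous β-keto acid, should lose CO2 on heating through its 2-alkylidene-4-hydroxychromene tautomer (decarboxylation of the heteroarylacetic acid type), which turns C1' into CH2; the ether cleavage is anhydrous, so ring B is not opened and the methyl group cannot move from C6 to C8 by a Wessely–Moser rearrangement.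

Compound list
1 | 2,6-dimethoxytoluene (1,3-dimethoxy-2-methylbenzene) | COc1cccc(OC)c1C | starting material
2 | 2-(3,5-dimethoxy-4-methylphenyl)-4,4,5,5-tetramethyl-1,3,2-dioxaborolane | COc1cc(cc(OC)c1C)B1OC(C)(C)C(C)(C)O1 | intermediate
3 | 3,5-dimethoxy-4-methylphenol | COc1cc(O)cc(OC)c1C | intermediate
4 | 1-(6-hydroxy-2,4-dimethoxy-3-methylphenyl)ethanone | CC(=O)c1c(O)cc(OC)c(C)c1OC | intermediate
5 | 3-(6-hydroxy-2,4-dimethoxy-3-methylphenyl)-3-oxopropanedithioic acid (present as its potassium salt) | COc1cc(O)c(C(=O)CC(=S)S)c(OC)c1C | intermediate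
6 | 4-hydroxy-5,7-dimethoxy-6-methyl-2H-chromene-2-thione | COc1cc2oc(=S)cc(O)c2c(OC)c1C | intermediate
7 | triacontanoic acid | CCCCCCCCCCCCCCCCCCCCCCCCCCCCCC(=O)O | starting material
8 | triacontanoyl chloride | CCCCCCCCCCCCCCCCCCCCCCCCCCCCCC(=O)Cl | intermediate
9 | 2-bromotriacontanoyl chloride (racemic) | CCCCCCCCCCCCCCCCCCCCCCCCCCCCC(Br)C(=O)Cl | intermediate
10 | tert-butyl 2-bromotriacontanoate (racemic) | CCCCCCCCCCCCCCCCCCCCCCCCCCCCC(Br)C(=O)OC(C)(C)C | intermediate
11 | tert-butyl 2-[(5,7-dimethoxy-6-methyl-4-oxo-4H-chromen-2-yl)sulfanyl]triacontanoate (racemic) | CCCCCCCCCCCCCCCCCCCCCCCCCCCCC(Sc1cc(=O)c2c(OC)c(C)c(OC)cc2o1)C(=O)OC(C)(C)C | intermediate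
12 | tert-butyl 2-(5,7-dimethoxy-6-methyl-4-oxo-4H-chromen-2-yl)triacontanoate (racemic) | CCCCCCCCCCCCCCCCCCCCCCCCCCCCC(C(=O)OC(C)(C)C)c1cc(=O)c2c(OC)c(C)c(OC)cc2o1 | intermediate
13 | 2-(5,7-dihydroxy-6-methyl-4-oxo-4H-chromen-2-yl)triacontanoic acid (racemic) | CCCCCCCCCCCCCCCCCCCCCCCCCCCCC(C(=O)O)c1cc(=O)c2c(O)c(C)c(O)cc2o1 | intermediate
14 | 5,7-dihydroxy-6-methyl-2-nonacosyl-4H-chromen-4-one | CCCCCCCCCCCCCCCCCCCCCCCCCCCCCc1cc(=O)c2c(O)c(C)c(O)cc2o1 | target

Total step count: 6. Longest linear sequence: 5 (steps 1, 2, 3, 5, 6).

Steps most likely to fail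

Step 5. Three things may go wrong.
- The tethered enolate may fail to add to C2, whose acceptor strength is lowered by the two methoxy donors of ring A.
- Sulfur transfer to phosphorus may stall after the shift from sulfur to carbon.
- Intermolecular addition–elimination may overtake the intramolecular path.

The fallback uses known chemistry, forms the same C1'–C2 bond by a radical route, sets out from 4 and 7 and comes back to the route at 14. Vilsmeier–Haack double formylation of 4 (POCl3, DMF) closes ring B to 5,7-dimethoxy-6-methyl-4-oxo-4H-chromene-3-carbaldehyde F1. Pinnick oxidation (NaClO2, sulfamic acid) then gives 5,7-dimethoxy-6-methyl-4-oxo-4H-chromene-3-carboxylic acid F2. Acid 7 is converted with N-hydroxyphthalimide, DIC and DMAP into 1,3-dioxoisoindolin-2-yl triacontanoate F3. The doubly decarboxylative Giese reaction of F2 and F3 (Ru(bpy)3(PF6)2, iPr2NEt, CH2Cl2, blue LEDs) should add the nonacosyl radical to the unsubstituted C2 and release the helper at C3 as CO2. This gives racemic 5,7-dimethoxy-6-methyl-2-nonacosylchroman-4-one F4. Dehydrogenation with IBX in DMSO at 85 °C restores the C2=C3 bond in 5,7-dimethoxy-6-methyl-2-nonacosyl-4H-chromen-4-one F5, and BBr3 in CH2Cl2 gives 14.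

Step 6. Cleavage of the ether at C7, which has no chelation help, may be slow. Boron chelates of the waxy substrate may dissolve poorly, and decarboxylation may stay incomplete.

The fallback splits the unmasking into a Lewis-acid stage and a nucleophilic stage, sets out from 12 and comes back at 14. BCl3 in CH2Cl2 (−20 °C → rt) should take off only the tert-butyl ester and the chelated 5-O-methyl group, giving 2-(5-hydroxy-7-methoxy-6-methyl-4-oxo-4H-chromen-2-yl)triacontanoic acid F6. Heating F6 in dioxane at 100 °C gives 5-hydroxy-7-methoxy-6-methyl-2-nonacosyl-4H-chromen-4-one F7. The remaining 7-O-methyl group, the methyl of a vinylogous ester, is then removed by SN2 attack of NaSEt in DMF at 120 °C to give 14.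

Step 4. α-Bromination of the waxy acid chloride may be incomplete or go twice, and dehydrohalogenation to a ketene may interfere with the hindered alcoholysis.

The fallback reverses the order (ester first, bromine second, through an enolate derivative), sets out from 7 and comes back at 10. Acid chloride 8, made from 7 with SOCl2, is treated with t-BuOH and pyridine to give tert-butyl triacontanoate F8. LDA and Me3SiCl in THF at −20 °C convert F8 into its silyl ketene acetal, 1-tert-butoxy-1-(trimethylsilyloxy)triacont-1-ene F9. NBS in THF at 0 °C then brominates F9 at C2 to give 10.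

Further compounds
F1 | step 5 | 5,7-dimethoxy-6-methyl-4-oxo-4H-chromene-3-carbaldehyde | COc1cc2occ(C=O)c(=O)c2c(OC)c1C
F2 | step 5 | 5,7-dimethoxy-6-methyl-4-oxo-4H-chromene-3-carboxylic acid | COc1cc2occ(C(=O)O)c(=O)c2c(OC)c1C
F3 | step 5 | 1,3-dioxoisoindolin-2-yl triacontanoate | CCCCCCCCCCCCCCCCCCCCCCCCCCCCCC(=O)ON1C(=O)c2ccccc2C1=O
F4 | step 5 | 5,7-dimethoxy-6-methyl-2-nonacosylchroman-4-one (racemic) | CCCCCCCCCCCCCCCCCCCCCCCCCCCCCC1CC(=O)c2c(OC)c(C)c(OC)cc2O1
F5 | step 5 | 5,7-dimethoxy-6-methyl-2-nonacosyl-4H-chromen-4-one | CCCCCCCCCCCCCCCCCCCCCCCCCCCCCc1cc(=O)c2c(OC)c(C)c(OC)cc2o1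
F6 | step 6 | 2-(5-hydroxy-7-methoxy-6-methyl-4-oxo-4H-chromen-2-yl)triacontanoic acid (racemic) | CCCCCCCCCCCCCCCCCCCCCCCCCCCCC(C(=O)O)c1cc(=O)c2c(O)c(C)c(OC)cc2o1
F7 | step 6 | 5-hydroxy-7-methoxy-6-methyl-2-nonacosyl-4H-chromen-4-one | CCCCCCCCCCCCCCCCCCCCCCCCCCCCCc1cc(=O)c2c(O)c(C)c(OC)cc2o1
F8 | step 4 | tert-butyl triacontanoate | CCCCCCCCCCCCCCCCCCCCCCCCCCCCCC(=O)OC(C)(C)C
F9 | step 4 | 1-tert-butoxy-1-(trimethylsilyloxy)triacont-1-ene (mixture of alkene isomers) | CCCCCCCCCCCCCCCCCCCCCCCCCCCCC=C(OC(C)(C)C)O[Si](C)(C)C
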